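**Plan**
1. Retrosynthesis (naphthalene locants primed: C2′ is bonded to abietane C7, C3′ lies between C2′ and the isopropyl-bearing C4′, C1′ is the other ortho carbon, C8′ carries the keto chain): the aryl ether bond O–C3′ of the dihydrofuran is cut first, by C–H etherification of a 6α-hydroxy-7α-naphthyl abietane.
2. The C7–C2′ and C6–O bonds are cut next, together: syn arylboration/oxidation of the C6=C7 alkene of protected 6,7-didehydrohinokiol with a 7-bromonaphthalene. Last come the keto chain (Heck reaction) and ring B of the naphthalene (tetralone route).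
3. Forward: the naphthalene is built on a bromotoluene ring (Wittig, Friedel–Crafts, Grignard, aromatization), the chain is attached, and the only unhindered ring C–H is borylated and brominated. Rings A–C of the abietane come intact from hinokiol; the dihydrofuran ring is closed last, before global deprotection.
4. Stereochemistry: C3, C5 and C10 come from natural hinokiol; C6 and C7 are set together by α-face syn addition of boron and aryl; the ring closure touches no stereocentre.
5. Enabling feature: the equatorial 6α-OH is gauche to the pseudoaxial 7α-naphthyl group, so O6 and C3′–H are 1,5-related (six-membered palladacycle). The other ortho C–H (C1′) is blocked by the peri C8′ chain, and C14–H of ring C is out of reach.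

Key step: step 13

Assumption: hinokiol (natural 3β,12-dihydroxyabieta-8,11,13-triene), sold as an isolated natural product, is used as the chiral starting material; its C3, C5 and C10 configurations are those of the target.

**Route**

Step 1
Reactants: 1 2-bromo-3-methylbenzaldehyde; 2 (2-carboxyethyl)triphenylphosphonium bromide
Product: 3 (E)-4-(2-bromo-3-methylphenyl)but-3-enoic acid
Conditions: NaHMDS (2.1 equiv), THF, −78 °C to rt; then aq. HCl
Reagents that add atoms: none
Why: Wittig olefination with the ylide carboxylate of the 2-carboxyethyl phosphonium salt should give the β,γ-unsaturated acid, whose alkene geometry is irrelevant because the double bond is saturated next.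

Step 2
Reactants: 3 (E)-4-(2-bromo-3-methylphenyl)but-3-enoic acid
Product: 4 4-(2-bromo-3-methylphenyl)butanoic acid
Conditions: H2 (4 atm), RhCl(PPh3)3 (3 mol%), toluene/EtOH, 40 °C
Reagents that add atoms: none
Why: Homogeneous hydrogenation with RhCl(PPh3)3 should saturate the disubstituted alkene without hydrogenolysis of the aryl bromide.

Step 3
Reactants: 4 4-(2-bromo-3-methylphenyl)butanoic acid
Product: 5 5-bromo-6-methyl-3,4-dihydronaphthalen-1(2H)-one
Conditions: P2O5/MeSO3H (1:10 w/w), 60 °C
Reagents that add atoms: none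
Why: Intramolecular Friedel–Crafts acylation can take place only at the single free position ortho to the chain (para to the methyl group), which gives the 1-tetralone.

Step 4
Reactants: 5 5-bromo-6-methyl-3,4-dihydronaphthalen-1(2H)-one
Product: 6 5-bromo-6-methyl-1-(propan-2-yl)-1,2,3,4-tetrahydronaphthalen-1-ol (racemic)
Conditions: i-PrMgCl (1.5 equiv), anhydrous CeCl3 (1.5 equiv), THF, −78 to 0 °C; aq. NH4Cl
Reagents that add atoms: isopropylmagnesium chloride, CC(C)[Mg]Cl
Why: Grignard 1,2-addition in the presence of CeCl3, which suppresses enolization and reduction of the tetralone, installs the isopropyl group; the racemic carbinol centre is destroyed in the next step.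

Step 5
Reactants: 6 5-bromo-6-methyl-1-(propan-2-yl)-1,2,3,4-tetrahydronaphthalen-1-ol
Product: 8 1-bromo-2-methyl-5-(propan-2-yl)naphthalene, via dihydronaphthalene 7 (not isolated)
Conditions: TsOH·H2O (cat.), toluene, reflux with water separator; then DDQ (1.2 equiv), 80 °C
Reagents that add atoms: none
Why: Acid-catalysed E1 dehydration of the tertiary benzylic alcohol followed by DDQ dehydrogenation of the dihydronaphthalene should aromatize the second ring.

Step 6
Reactants: 8 1-bromo-2-methyl-5-(propan-2-yl)naphthalene; 9 4-methylpent-1-en-3-ol (racemic)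
Product: 10 4-methyl-1-[2-methyl-5-(propan-2-yl)naphthalen-1-yl]pentan-3-one
Conditions: Pd(OAc)2 (5 mol%), P(t-Bu)3·HBF4 (10 mol%), NaHCO3, Bu4NCl, DMF, 110 °C
Reagents that add atoms: none
Why: Mizoroki–Heck arylation of the allylic alcohol at its terminal carbon, β-hydride elimination toward the carbinol and enol–keto tautomerization should give the saturated β-aryl ketone directly.

Step 7
Reactants: 10 4-methyl-1-[2-methyl-5-(propan-2-yl)naphthalen-1-yl]pentan-3-one
Product: 12 1-[7-bromo-2-methyl-5-(propan-2-yl)naphthalen-1-yl]-4-methylpentan-3-one, via arylboronate 11 (not isolated)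
Conditions: [Ir(OMe)(cod)]2 (1.5 mol%), 4,4′-di-tert-butyl-2,2′-bipyridine (3 mol%), B2pin2 (0.6 equiv), THF, 80 °C; evaporate; then CuBr2 (3 equiv), MeOH/H2O (1:1), 80 °C
Reagents that add atoms: bis(pinacolato)diboron, CC1(C)OB(OC1(C)C)B1OC(C)(C)C(C)(C)O1 (boron of 11 only); copper dibromide, [Cu+2].[Br-].[Br-] (bromine of 12)
Why: Iridium-catalysed C–H borylation is sterically controlled and C7–H is the only ring C–H that is neither ortho nor peri to a substituent; the boronate is then converted into the bromide by CuBr2 (halodeboronation) in the same flask.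

Step 8
Reactants: 12 1-[7-bromo-2-methyl-5-(propan-2-yl)naphthalen-1-yl]-4-methylpentan-3-one
Product: 13 2-{2-[7-bromo-2-methyl-5-(propan-2-yl)naphthalen-1-yl]ethyl}-2-(propan-2-yl)-1,3-dioxolane
Conditions: HOCH2CH2OH (5 equiv), TsOH (cat.), benzene, reflux, water separator
Reagents that add atoms: ethylene glycol, OCCO
Why: Acid-catalysed ketalization with azeotropic removal of water masks the ketone against the alkoxide base, the boryl-copper species and α-arylation in step 11.

Step 9
Reactants: 14 hinokiol
Product: 15 3β,12-bis(methoxymethoxy)abieta-8,11,13-triene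
Conditions: NaH (3 equiv), MOMCl (3 equiv), THF/DMF, 0 °C to rt
Reagents that add atoms: chloromethyl methyl ether, COCCl
Why: Williamson-type alkylation of the phenoxide and of the secondary alkoxide gives two base-stable acetals that can be removed together with the ketal by acid at the end.

Step 10
Reactants: 15 3β,12-bis(methoxymethoxy)abieta-8,11,13-triene
Product: 16 3β,12-bis(methoxymethoxy)abieta-6,8,11,13-tetraene
Conditions: DDQ (1.2 equiv), dry 1,4-dioxane, 80 °C
Reagents that add atoms: none
Why: DDQ abstracts hydride from benzylic C7, which is para to the C12 oxygen, and loss of H6 gives the styrenyl C6=C7 alkene (benzylic dehydrogenation).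

Step 11
Reactants: 16 3β,12-bis(methoxymethoxy)abieta-6,8,11,13-tetraene; 13 2-{2-[7-bromo-2-methyl-5-(propan-2-yl)naphthalen-1-yl]ethyl}-2-(propan-2-yl)-1,3-dioxolane
Product: 17 3β,12-bis(methoxymethoxy)-7α-{4-isopropyl-7-methyl-8-[2-(2-isopropyl-1,3-dioxolan-2-yl)ethyl]naphthalen-2-yl}-6α-(4,4,5,5-tetramethyl-1,3,2-dioxaborolan-2-yl)abieta-8,11,13-triene
Conditions: CuCl (5 mol%), SIMes·HCl (6 mol%), Pd(OAc)2 (2.5 mol%), RuPhos (5 mol%), B2pin2 (1.5 equiv), NaOt-Bu (1.6 equiv), 13 (1.3 equiv), toluene/THF, rt to 40 °C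
Reagents that add atoms: bis(pinacolato)diboron, CC1(C)OB(OC1(C)C)B1OC(C)(C)C(C)(C)O1
Why: In this cooperative copper/palladium arylboration of a cyclic alkenylarene, Cu–Bpin adds syn across C6=C7 from the α face (opposite the axial C10 and C4β methyl groups) with boron on C6 and copper on benzylic C7, and stereoretentive transmetalation to the arylpalladium bromide with reductive elimination places the naphthyl group 7α, cis to the 6α-boron.

Step 12
Reactants: 17 the 6α-boryl-7α-naphthyl compound of step 11
Product: 18 3β,12-bis(methoxymethoxy)-7α-{4-isopropyl-7-methyl-8-[2-(2-isopropyl-1,3-dioxolan-2-yl)ethyl]naphthalen-2-yl}abieta-8,11,13-trien-6α-ol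
Conditions: 30% H2O2, 3 M NaOH, THF, 0 °C to rt
Reagents that add atoms: hydrogen peroxide, OO
Why: Alkaline peroxide oxidation of the secondary pinacol boronate proceeds by 1,2-migration from boron to oxygen with retention at C6 and should give the 6α-alcohol.

Step 13
Reactants: 18 the 6α-hydroxy-7α-naphthyl compound of step 12
Product: 19 bis(methoxymethyl) ether and dioxolane ketal of the target (6α-O–C3′ ether; cis-fused dihydronaphtho[2,3-b]furan on the α face of ring B)
Conditions: Pd(OAc)2 (10 mol%), PhI(OAc)2 (1.5 equiv), Li2CO3 (1.5 equiv), C6F6, 100 °C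
Reagents that add atoms: none
Why: Proposed new method: the closest known reaction type is the hydroxyl-directed C–H activation/C–O cyclization of tertiary 2-arylethanols to dihydrobenzofurans (Pd(OAc)2, PhI(OAc)2), extended here to a hindered secondary carbinol and to a naphthalene β-C–H; mechanistically the lithium alkoxide of 18 binds divalent palladium, acetate- or carbonate-assisted metalation of C3′–H gives a six-membered alkoxy-palladacycle, PhI(OAc)2 oxidizes it to tetravalent palladium, and C(sp2)–O reductive elimination releases 19. The single ring closed is the dihydrofuran, formed by contraction of the six-membered palladacycle to the five-membered ether in the reductive elimination; no stereocentre is created, and the preset cis relation of the equatorial 6α-oxygen and the pseudoaxial 7α-naphthyl group (gauche, about 60°) is what allows the palladacycle. Site selectivity between the two ortho C–H bonds of the naphthyl group is required: C1′–H is peri to the C8′ methylene, so an in-plane C–Pd bond there meets severe peri strain, whereas C3′–H is flanked only by the isopropyl group, which can turn its methine hydrogen toward the metal. C14–H of ring C is out of reach because the 6α-oxygen is anti to C8. Chemoselectivity against oxidation of the carbinol is also required: β-hydride elimination needs the palladium to reach the axial 6β-hydrogen, which lies between the axial C4β and C10 methyl groups, and this should retard it relative to metalation. The MOM ethers and the dioxolane are inert to the weakly basic, non-nucleophilic medium.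

Step 14
Reactants: 19 the protected pentacyclic ether of step 13
Product: 20 CNP0584944.1 (target)
Conditions: 3 M aq. HCl, THF/MeOH, 45 °C
Reagents that add atoms: water, O
Why: Aqueous acid hydrolyses both MOM acetals and the dioxolane in one operation, while the aryl alkyl ether of the dihydrofuran and all stereocentres are unaffected.

**Compound list**
1 | 2-bromo-3-methylbenzaldehyde | Cc1cccc(C=O)c1Br | starting material
2 | (2-carboxyethyl)triphenylphosphonium bromide | OC(=O)CC[P+](c1ccccc1)(c1ccccc1)c1ccccc1.[Br-] | starting material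
3 | (E)-4-(2-bromo-3-methylphenyl)but-3-enoic acid (E isomer drawn; both isomers are carried on) | Cc1cccc(/C=C/CC(=O)O)c1Br | intermediate
4 | 4-(2-bromo-3-methylphenyl)butanoic acid | Cc1cccc(CCCC(=O)O)c1Br | intermediate
5 | 5-bromo-6-methyl-3,4-dihydronaphthalen-1(2H)-one | Cc1ccc2c(c1Br)CCCC2=O | intermediate
6 | 5-bromo-6-methyl-1-(propan-2-yl)-1,2,3,4-tetrahydronaphthalen-1-ol (racemic) | Cc1ccc2c(c1Br)CCCC2(O)C(C)C | intermediate
7 | 8-bromo-7-methyl-4-(propan-2-yl)-1,2-dihydronaphthalene | Cc1ccc2c(c1Br)CCC=C2C(C)C | intermediate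
8 | 1-bromo-2-methyl-5-(propan-2-yl)naphthalene | Cc1ccc2c(C(C)C)cccc2c1Br | intermediate
9 | 4-methylpent-1-en-3-ol (racemic) | C=CC(O)C(C)C | starting material
10 | 4-methyl-1-[2-methyl-5-(propan-2-yl)naphthalen-1-yl]pentan-3-one | Cc1ccc2c(C(C)C)cccc2c1CCC(=O)C(C)C | intermediate
11 | 4-methyl-1-[2-methyl-5-(propan-2-yl)-7-(4,4,5,5-tetramethyl-1,3,2-dioxaborolan-2-yl)naphthalen-1-yl]pentan-3-one | Cc1ccc2c(C(C)C)cc(B3OC(C)(C)C(C)(C)O3)cc2c1CCC(=O)C(C)C | intermediate
12 | 1-[7-bromo-2-methyl-5-(propan-2-yl)naphthalen-1-yl]-4-methylpentan-3-one | Cc1ccc2c(C(C)C)cc(Br)cc2c1CCC(=O)C(C)C | intermediate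
13 | 2-{2-[7-bromo-2-methyl-5-(propan-2-yl)naphthalen-1-yl]ethyl}-2-(propan-2-yl)-1,3-dioxolane | Cc1ccc2c(C(C)C)cc(Br)cc2c1CCC1(C(C)C)OCCO1 | intermediate
14 | hinokiol, abieta-8,11,13-triene-3β,12-diol (5α-H, 10β-methyl) | C1Cc2cc(C(C)C)c(O)cc2[C@@]2(C)CC[C@H](O)C(C)(C)[C@H]12 | starting material
15 | 3β,12-bis(methoxymethoxy)abieta-8,11,13-triene | C1Cc2cc(C(C)C)c(OCOC)cc2[C@@]2(C)CC[C@H](OCOC)C(C)(C)[C@H]12 | intermediate
16 | 3β,12-bis(methoxymethoxy)abieta-6,8,11,13-tetraene | C1=Cc2cc(C(C)C)c(OCOC)cc2[C@@]2(C)CC[C@H](OCOC)C(C)(C)[C@H]12 | intermediate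
17 | 3β,12-bis(methoxymethoxy)-7α-{4-isopropyl-7-methyl-8-[2-(2-isopropyl-1,3-dioxolan-2-yl)ethyl]naphthalen-2-yl}-6α-(pinacolboryl)abieta-8,11,13-triene (H6 and H7 both β) | Cc1ccc2c(C(C)C)cc(cc2c1CCC1(C(C)C)OCCO1)[C@H]1c2cc(C(C)C)c(OCOC)cc2[C@@]2(C)CC[C@H](OCOC)C(C)(C)[C@@H]2[C@H]1B1OC(C)(C)C(C)(C)O1 | intermediate
18 | 3β,12-bis(methoxymethoxy)-7α-{4-isopropyl-7-methyl-8-[2-(2-isopropyl-1,3-dioxolan-2-yl)ethyl]naphthalen-2-yl}abieta-8,11,13-trien-6α-ol | Cc1ccc2c(C(C)C)cc(cc2c1CCC1(C(C)C)OCCO1)[C@H]1c2cc(C(C)C)c(OCOC)cc2[C@@]2(C)CC[C@H](OCOC)C(C)(C)[C@@H]2[C@H]1O | intermediate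
19 | protected target: 3β,12-bis(methoxymethoxy)abieta-8,11,13-triene carrying the cis-fused dihydrofuran (O on C6α and on naphthalene C3′; C7α bonded to C2′), with 4′-isopropyl, 7′-methyl and 8′-[2-(2-isopropyl-1,3-dioxolan-2-yl)ethyl] | Cc1ccc2c(C(C)C)c3c(cc2c1CCC1(C(C)C)OCCO1)[C@H]1c2cc(C(C)C)c(OCOC)cc2[C@@]2(C)CC[C@H](OCOC)C(C)(C)[C@@H]2[C@H]1O3 | intermediate
20 | CNP0584944.1: the same pentacyclic ether with free 3β-OH and 12-OH and the 4-methyl-3-oxopentyl chain on C8′ | Cc1ccc2c(C(C)C)c3c(cc2c1CCC(=O)C(C)C)[C@H]1c2cc(C(C)C)c(O)cc2[C@@]2(C)CC[C@H](O)C(C)(C)[C@@H]2[C@H]1O3 | target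

**Count**
Total steps: 14. Longest linear sequence: 12 (steps 1–8, then 11–14, from aldehyde 1); the hinokiol branch contributes steps 9–10.

**Steps most likely to fail**

Step 13 (proposed new method). The palladium alkoxide may undergo β-hydride elimination, oxidizing the C6 carbinol to the ketone faster than C–H metalation, or metalation may occur at C1′ instead of C3′. The fallback uses known chemistry only: ketone α-fluorination, the operations of steps 4–8, 11 and 12, and intramolecular SNAr of an aryl fluoride by an alkoxide. It sets out from tetralone 5 and returns at 19. Tetralone 5 is fluorinated at C2 (LiHMDS, N-fluorobenzenesulfonimide, THF, −78 °C) to 5-bromo-2-fluoro-6-methyl-3,4-dihydronaphthalen-1(2H)-one F1. Addition of i-PrMgCl/CeCl3 gives 5-bromo-2-fluoro-6-methyl-1-(propan-2-yl)-1,2,3,4-tetrahydronaphthalen-1-ol F2. TsOH and then DDQ lead through 8-bromo-3-fluoro-7-methyl-4-(propan-2-yl)-1,2-dihydronaphthalene F3 to 1-bromo-6-fluoro-2-methyl-5-(propan-2-yl)naphthalene F4. Heck reaction with 9 gives 1-[6-fluoro-2-methyl-5-(propan-2-yl)naphthalen-1-yl]-4-methylpentan-3-one F5. Borylation at C7, now ortho to fluorine and still the only unhindered C–H, gives 1-[6-fluoro-2-methyl-5-(propan-2-yl)-7-(pinacolboryl)naphthalen-1-yl]-4-methylpentan-3-one F6, and CuBr2 converts it into 1-[7-bromo-6-fluoro-2-methyl-5-(propan-2-yl)naphthalen-1-yl]-4-methylpentan-3-one F7. Ketalization gives 2-{2-[7-bromo-6-fluoro-2-methyl-5-(propan-2-yl)naphthalen-1-yl]ethyl}-2-(propan-2-yl)-1,3-dioxolane F8. Arylboration of 16 with F8 should give the 6α-pinacolboryl-7α-(3-fluoronaphthalen-2-yl) analogue of 17 F9, and alkaline peroxide the 3′-fluoro analogue of alcohol 18 F10. KHMDS in THF/DMF at 60–80 °C then closes the same O–C3′ bond by displacement of fluoride and gives 19.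

Step 11. Borylcupration of the hindered C6=C7 bond may be slow, or transmetalation of the benzylic copper may proceed with inversion and give the anti (7β-aryl) isomer. The fallback sets out from 16 and returns at 18. Epoxidation on the α face with dimethyldioxirane (acetone, −20 °C) gives 6α,7α-epoxy-3β,12-bis(methoxymethoxy)abieta-8,11,13-triene F11. Bromide 13 is converted (t-BuLi, −78 °C; then Et2AlCl) into the aryl(diethyl)alane. This opens the epoxide at the benzylic C7, which is stabilized by the para oxygen, and delivers the aryl group from the aluminium alkoxide on the same α face. Such syn opening is known for cation-stabilized epoxides such as glycal epoxides, and it would give 18 directly, without boronate 17.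

Step 10. The electron-rich styrene product may be oxidized further (second hydride abstraction, or hydration of the C7 cation to the 7-ketone), and the acetals may be lost. The fallback sets out from 15 and returns at 16. Benzylic oxidation with CrO3/3,5-dimethylpyrazole (CH2Cl2, −20 °C) gives 3β,12-bis(methoxymethoxy)abieta-8,11,13-trien-7-one F12. NaBH4 (MeOH, 0 °C) gives 3β,12-bis(methoxymethoxy)abieta-8,11,13-trien-7-ol F13 as an epimer mixture. Dehydration with the Burgess reagent (benzene, 50 °C) gives 16.

**Further compounds**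
F1 | step 13 | 5-bromo-2-fluoro-6-methyl-3,4-dihydronaphthalen-1(2H)-one (racemic) | Cc1ccc2c(c1Br)CCC(F)C2=O
F2 | step 13 | 5-bromo-2-fluoro-6-methyl-1-(propan-2-yl)-1,2,3,4-tetrahydronaphthalen-1-ol (diastereomer mixture) | Cc1ccc2c(c1Br)CCC(F)C2(O)C(C)C
F3 | step 13 | 8-bromo-3-fluoro-7-methyl-4-(propan-2-yl)-1,2-dihydronaphthalene | Cc1ccc2c(c1Br)CCC(F)=C2C(C)C
F4 | step 13 | 1-bromo-6-fluoro-2-methyl-5-(propan-2-yl)naphthalene | Cc1ccc2c(C(C)C)c(F)ccc2c1Br
F5 | step 13 | 1-[6-fluoro-2-methyl-5-(propan-2-yl)naphthalen-1-yl]-4-methylpentan-3-one | Cc1ccc2c(C(C)C)c(F)ccc2c1CCC(=O)C(C)C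
F6 | step 13 | 1-[6-fluoro-2-methyl-5-(propan-2-yl)-7-(4,4,5,5-tetramethyl-1,3,2-dioxaborolan-2-yl)naphthalen-1-yl]-4-methylpentan-3-one | Cc1ccc2c(C(C)C)c(F)c(B3OC(C)(C)C(C)(C)O3)cc2c1CCC(=O)C(C)C
F7 | step 13 | 1-[7-bromo-6-fluoro-2-methyl-5-(propan-2-yl)naphthalen-1-yl]-4-methylpentan-3-one | Cc1ccc2c(C(C)C)c(F)c(Br)cc2c1CCC(=O)C(C)C
F8 | step 13 | 2-{2-[7-bromo-6-fluoro-2-methyl-5-(propan-2-yl)naphthalen-1-yl]ethyl}-2-(propan-2-yl)-1,3-dioxolane | Cc1ccc2c(C(C)C)c(F)c(Br)cc2c1CCC1(C(C)C)OCCO1
F9 | step 13 | 3′-fluoro analogue of 17 (6α-pinacolboryl, 7α-(3-fluoronaphthalen-2-yl)) | Cc1ccc2c(C(C)C)c(F)c(cc2c1CCC1(C(C)C)OCCO1)[C@H]1c2cc(C(C)C)c(OCOC)cc2[C@@]2(C)CC[C@H](OCOC)C(C)(C)[C@@H]2[C@H]1B1OC(C)(C)C(C)(C)O1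
F10 | step 13 | 3′-fluoro analogue of 18 (6α-ol, 7α-(3-fluoronaphthalen-2-yl)) | Cc1ccc2c(C(C)C)c(F)c(cc2c1CCC1(C(C)C)OCCO1)[C@H]1c2cc(C(C)C)c(OCOC)cc2[C@@]2(C)CC[C@H](OCOC)C(C)(C)[C@@H]2[C@H]1O
F11 | step 11 | 6α,7α-epoxy-3β,12-bis(methoxymethoxy)abieta-8,11,13-triene | O1[C@H]2c3cc(C(C)C)c(OCOC)cc3[C@@]3(C)CC[C@H](OCOC)C(C)(C)[C@@H]3[C@@H]12
F12 | step 10 | 3β,12-bis(methoxymethoxy)abieta-8,11,13-trien-7-one | C1C(=O)c2cc(C(C)C)c(OCOC)cc2[C@@]2(C)CC[C@H](OCOC)C(C)(C)[C@H]12
F13 | step 10 | 3β,12-bis(methoxymethoxy)abieta-8,11,13-trien-7-ol (C7 epimer mixture) | C1C(O)c2cc(C(C)C)c(OCOC)cc2[C@@]2(C)CC[C@H](OCOC)C(C)(C)[C@H]12
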